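**Retrosynthetic overview**
1. The acid comes from its methyl ester; the side-chain bond C1'–C2' is cut (Wittig reaction, then diimide) into a bicyclic Z-allylic phosphonium salt and a 6-formyl-1,2-dioxane whose carbons all come from geraniol.
2. Dioxane: both O atoms come from H2O2; C6–O is made by inverting perhydrolysis of a Sharpless epoxide, C3–O by inverting SN2 ring closure on the mesylate of an anti-crotylation product.
3. Bicycle (numbered C1–C8a as 5,5-dimethyl-3,4,5,6,7,8-hexahydronaphthalen-2(1H)-ylidene): ring B starts as an anisole ring and ring A is closed on it in one operation by a palladium-catalysed C(sp3)–H activation/alkyne [4+2] annulation that forms C8–C8a and C6–C7.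
4. Enabling feature: the quaternary C5 with its two methyl groups sits on ring-fusion carbon C4a, next to C8a; C5, C6 and the two methyls can therefore be a tert-butyl group ortho to an aryl triflate, whose three equivalent methyl groups supply the C–H bond that becomes C6.
5. Ring order: ring B (aromatic) → ring A (key step) → Birch reduction sets the C4a=C8a alkene and the C2 ketone → Z exocyclic alkene by 1,4-hydroboration of a 2-vinyl-1,3-diene; the dioxane ring is closed on the separate fragment before the union.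

Key step: step 4

Remark: C1' is the CH2 on dioxane C6, C2' the next CH2 and C3' the exocyclic alkene CH; the target is (2S)-2-{(3R,6S)-6-[(3Z)-3-(bicyclic ylidene)propyl]-6-methyl-1,2-dioxan-3-yl}propanoic acid.

**Bicyclic fragment**

Step 1
Reactants: 1 resorcinol; 2 tert-butanol
Product: 3 4-tert-butylbenzene-1,3-diol
Conditions: 85% H3PO4, toluene, 70 °C, excess of 1
Reagents that add atoms: none
Why: Friedel–Crafts alkylation by the tert-butyl cation should occur at C4, the unhindered position ortho to one hydroxyl and para to the other, and the excess of 1 limits dialkylation.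

Step 2
Reactants: 3 4-tert-butylbenzene-1,3-diol
Product: 4 2-tert-butyl-5-methoxyphenol
Conditions: MeI (1.0 equiv), K2CO3 (1.0 equiv), acetone, rt
Reagents that add atoms: iodomethane, CI
Why: Williamson ether synthesis should take the unhindered hydroxyl para to the tert-butyl group ahead of the one flanked by it.

Step 3
Reactants: 4 2-tert-butyl-5-methoxyphenol
Product: 5 2-tert-butyl-5-methoxyphenyl trifluoromethanesulfonate
Conditions: Tf2O, pyridine, CH2Cl2, 0 °C
Reagents that add atoms: trifluoromethanesulfonic anhydride, O=S(=O)(OS(=O)(=O)C(F)(F)F)C(F)(F)F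
Why: O-sulfonylation of the remaining phenol gives the aryl triflate that places the oxidative-addition site ortho to the tert-butyl group.

Step 4
Reactants: 5 2-tert-butyl-5-methoxyphenyl trifluoromethanesulfonate; 6 bis(trimethylsilyl)acetylene
Product: 7 (6-methoxy-1,1-dimethyl-1,2-dihydronaphthalene-3,4-diyl)bis(trimethylsilane)
Conditions: Pd(OAc)2 (10 mol%), PCy3·HBF4 (20 mol%), CsOPiv (30 mol%), Cs2CO3 (1.5 equiv), 6 (4 equiv), mesitylene, 140 °C, sealed tube
Reagents that add atoms: none
Why: Proposed new method: oxidative addition of the aryl C–OTf bond to zerovalent palladium is followed by pivalate-assisted concerted metalation–deprotonation of a methyl C–H bond of the ortho tert-butyl group, giving a five-membered C(aryl),C(alkyl) palladacycle of divalent palladium; syn insertion of alkyne 6 into the Pd–aryl bond (forming target bond C8–C8a) and C(sp2)–C(sp3) reductive elimination of the vinyl and neopentyl ligands (forming C6–C7) then return zerovalent palladium. The closest known reaction types are the palladium-catalysed C(sp3)–H activation of 2-halo-tert-butylarenes to the same five-membered palladacycles and the [4+2] annulation of five-membered C(sp2),C(sp3)-palladacycles with internal alkynes. Ring A is closed as a six-membered ring in a formal [4+2] mode through a seven-membered palladacycle, with four atoms (C8a, C4a, C5, C6) from the arene and its tert-butyl group and two (C7, C8) from the alkyne. No stereocentre is formed. The step needs site selectivity in the C–H cleavage, which is secured because the three methyl groups are equivalent, the palladacycle is five-membered and the neopentyl-type palladium alkyl has no β-hydrogen. It also needs alkyne insertion to outrun reductive elimination to a benzocyclobutene, which the strain of the four-membered ring and the excess of 6 should favour; the two silyl groups make the alkyne internal, so no alkynyl C–H coupling can occur, and they are removed in step 5.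

Step 5
Reactants: 7 (6-methoxy-1,1-dimethyl-1,2-dihydronaphthalene-3,4-diyl)bis(trimethylsilane)
Product: 8 6-methoxy-1,1-dimethyl-1,2-dihydronaphthalene
Conditions: CF3CO2H, CH2Cl2, 0 °C to rt
Reagents that add atoms: none
Why: Protodesilylation of vinylsilanes by ipso protonation and loss of silicon from the β-silyl cation should remove both silyl groups of the acetylene equivalent.

Step 6
Reactants: 8 6-methoxy-1,1-dimethyl-1,2-dihydronaphthalene
Product: 11 5,5-dimethyl-3,4,5,6,7,8-hexahydronaphthalen-2(1H)-one, via tetralin 9 (not isolated), via enol ether 10 (not isolated)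
Conditions: Li, NH3(l), THF, t-BuOH, −78 to −33 °C; NH4Cl; then oxalic acid, THF/MeOH/H2O, rt
Reagents that add atoms: water, O
Why: Birch reduction should first saturate the styrene-type double bond and then give the 2,5-dihydroanisole in which the two alkyl-substituted ring-fusion carbons stay as the tetrasubstituted alkene, and mild hydrolysis of the enol ether should give the β,γ-unsaturated ketone without moving that alkene.

Step 7
Reactants: 11 5,5-dimethyl-3,4,5,6,7,8-hexahydronaphthalen-2(1H)-one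
Product: 12 5,5-dimethyl-3,4,5,6,7,8-hexahydronaphthalen-2-yl trifluoromethanesulfonate
Conditions: KN(SiMe3)2, THF, −78 °C; PhNTf2, −78 to 0 °C
Reagents that add atoms: N-phenylbis(trifluoromethanesulfonimide), O=S(=O)(N(c1ccccc1)S(=O)(=O)C(F)(F)F)C(F)(F)F
Why: Enol triflate formation: deprotonation at C1, the doubly activated CH2 between the carbonyl and the C4a=C8a alkene, should give the conjugated dienolate, which is O-triflated to the 1,3-dienyl triflate.

Step 8
Reactants: 12 5,5-dimethyl-3,4,5,6,7,8-hexahydronaphthalen-2-yl trifluoromethanesulfonate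
Product: 13 6-ethenyl-1,1-dimethyl-1,2,3,4,7,8-hexahydronaphthalene
Conditions: vinylboronic acid pinacol ester, Pd(PPh3)4 (5 mol%), K3PO4, dioxane/H2O, 60 °C
Reagents that add atoms: vinylboronic acid pinacol ester, C=CB1OC(C)(C)C(C)(C)O1
Why: Suzuki–Miyaura coupling of the dienyl triflate should give the 2-vinyl-1,3-diene.

Step 9
Reactants: 13 6-ethenyl-1,1-dimethyl-1,2,3,4,7,8-hexahydronaphthalene
Product: 15 (2Z)-2-(5,5-dimethyl-3,4,5,6,7,8-hexahydronaphthalen-2(1H)-ylidene)ethan-1-ol, via allylboronate 14 (not isolated)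
Conditions: Ni(cod)2 (5 mol%), PCy3 (5 mol%), pinacolborane, toluene, rt; then NaOH, H2O2, THF, 0 °C
Reagents that add atoms: pinacolborane (boryl group of 14), B1OC(C)(C)C(C)(C)O1; hydrogen peroxide, OO
Why: Nickel-catalysed 1,4-hydroboration of the less hindered 1,3-diene unit proceeds through the s-cis diene on zerovalent nickel, placing boron on the terminal carbon and hydrogen on C1, so the new exocyclic alkene should have the CH2B group cis to C1 (Z), and oxidation of the C–B bond occurs with retention and without allylic shift.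

Step 10
Reactants: 15 (2Z)-2-(5,5-dimethyl-3,4,5,6,7,8-hexahydronaphthalen-2(1H)-ylidene)ethan-1-ol
Product: 16 (2Z)-2-(2-bromoethylidene)-5,5-dimethyl-1,2,3,4,5,6,7,8-octahydronaphthalene
Conditions: CBr4, PPh3, CH2Cl2, −20 °C
Reagents that add atoms: carbon tetrabromide, BrC(Br)(Br)Br
Why: Appel bromination of the primary allylic alcohol is an SN2 displacement that should keep the position and Z geometry of the alkene at low temperature.

Step 11
Reactants: 16 (2Z)-2-(2-bromoethylidene)-5,5-dimethyl-1,2,3,4,5,6,7,8-octahydronaphthalene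
Product: 17 [(2Z)-2-(5,5-dimethyl-3,4,5,6,7,8-hexahydronaphthalen-2(1H)-ylidene)ethyl]triphenylphosphonium bromide
Conditions: PPh3, MeCN, rt
Reagents that add atoms: triphenylphosphine, c1ccc(cc1)P(c1ccccc1)c1ccccc1
Why: SN2 alkylation of the phosphine at the primary allylic carbon should give the Wittig salt.

**Dioxane fragment**

Step 12
Reactants: 18 geraniol
Product: 19 [(2S,3S)-3-methyl-3-(4-methylpent-3-en-1-yl)oxiran-2-yl]methanol
Conditions: Ti(OiPr)4 (cat.), L-(+)-diethyl tartrate, t-BuOOH, 4 Å molecular sieves, CH2Cl2, −20 °C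
Reagents that add atoms: tert-butyl hydroperoxide, CC(C)(C)OO
Why: Sharpless asymmetric epoxidation oxidises only the allylic alcohol alkene, and the L-tartrate ligand sets both epoxide stereocentres as (2S,3S).

Step 13
Reactants: 19 [(2S,3S)-3-methyl-3-(4-methylpent-3-en-1-yl)oxiran-2-yl]methanol
Product: 20 tert-butyl{[(2S,3S)-3-methyl-3-(4-methylpent-3-en-1-yl)oxiran-2-yl]methoxy}diphenylsilane
Conditions: t-BuPh2SiCl, imidazole, DMF, rt
Reagents that add atoms: tert-butyl(chloro)diphenylsilane, CC(C)(C)[Si](Cl)(c1ccccc1)c1ccccc1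
Why: Silylation protects the primary alcohol as an ether that should survive the acidic perhydrolysis of step 17.

Step 14
Reactants: 20 tert-butyl{[(2S,3S)-3-methyl-3-(4-methylpent-3-en-1-yl)oxiran-2-yl]methoxy}diphenylsilane
Product: 21 3-[(2S,3S)-3-({[tert-butyl(diphenyl)silyl]oxy}methyl)-2-methyloxiran-2-yl]propanal
Conditions: O3, CH2Cl2, −78 °C; Me2S
Reagents that add atoms: ozone, [O-][O+]=O
Why: Ozonolysis of the only alkene with reductive work-up should give the aldehyde and leave the epoxide and silyl ether untouched.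

Step 15
Reactants: 21 3-[(2S,3S)-3-({[tert-butyl(diphenyl)silyl]oxy}methyl)-2-methyloxiran-2-yl]propanal
Product: 22 (3R,4S)-6-[(2S,3S)-3-({[tert-butyl(diphenyl)silyl]oxy}methyl)-2-methyloxiran-2-yl]-3-methylhex-1-en-4-ol
Conditions: (E)-crotyldiisopinocampheylborane made from (−)-α-pinene [via (+)-Ipc2BOMe, (E)-but-2-ene, n-BuLi, KOt-Bu, BF3·OEt2], THF, −78 °C; then NaOH, H2O2, 0 °C
Reagents that add atoms: (E)-but-2-en-1-ylbis[(1S,2R,3S,5S)-2,6,6-trimethylbicyclo[3.1.1]heptan-3-yl]borane, C/C=C/CB([C@H]1C[C@H]2C[C@@H]([C@@H]1C)C2(C)C)[C@H]1C[C@H]2C[C@@H]([C@@H]1C)C2(C)C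
Why: Brown crotylboration through a chair six-membered transition state gives the anti product from the E-crotyl group, and the isopinocampheyl groups from (−)-α-pinene should direct attack to the Re face of the aldehyde, setting (3R,4S).

Step 16
Reactants: 22 (3R,4S)-6-[(2S,3S)-3-({[tert-butyl(diphenyl)silyl]oxy}methyl)-2-methyloxiran-2-yl]-3-methylhex-1-en-4-ol
Product: 23 (3R,4S)-6-[(2S,3S)-3-({[tert-butyl(diphenyl)silyl]oxy}methyl)-2-methyloxiran-2-yl]-3-methylhex-1-en-4-yl methanesulfonate
Conditions: MsCl, Et3N, CH2Cl2, 0 °C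
Reagents that add atoms: methanesulfonyl chloride, CS(=O)(=O)Cl
Why: Mesylation turns the secondary alcohol into a leaving group with its configuration unchanged.

Step 17
Reactants: 23 (3R,4S)-6-[(2S,3S)-3-({[tert-butyl(diphenyl)silyl]oxy}methyl)-2-methyloxiran-2-yl]-3-methylhex-1-en-4-yl methanesulfonate
Product: 24 (3R,4S,7R,8S)-9-{[tert-butyl(diphenyl)silyl]oxy}-7-hydroperoxy-8-hydroxy-3,7-dimethylnon-1-en-4-yl methanesulfonate
Conditions: anhydrous H2O2 in Et2O (excess), H3PMo12O40 (cat.), rt
Reagents that add atoms: hydrogen peroxide, OO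
Why: Acid-catalysed perhydrolysis of epoxides opens the trisubstituted epoxide at its tertiary carbon with inversion, which sets the future C6, while the neighbouring carbinol keeps its configuration.

Step 18
Reactants: 24 (3R,4S,7R,8S)-9-{[tert-butyl(diphenyl)silyl]oxy}-7-hydroperoxy-8-hydroxy-3,7-dimethylnon-1-en-4-yl methanesulfonate
Product: 25 (1S)-1-{(3R,6R)-6-[(2R)-but-3-en-2-yl]-3-methyl-1,2-dioxan-3-yl}-2-{[tert-butyl(diphenyl)silyl]oxy}ethan-1-ol
Conditions: Cs2CO3, DMF, 0 °C to rt
Reagents that add atoms: none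
Why: Intramolecular SN2 alkylation of the hydroperoxide (6-exo-tet) should close the 1,2-dioxane with inversion at the mesylate carbon, because the mild base deprotonates only the far more acidic hydroperoxide and not the alcohol.

Step 19
Reactants: 25 (1S)-1-{(3R,6R)-6-[(2R)-but-3-en-2-yl]-3-methyl-1,2-dioxan-3-yl}-2-{[tert-butyl(diphenyl)silyl]oxy}ethan-1-ol
Product: 27 (2S)-2-{(3R,6R)-6-[(1S)-2-{[tert-butyl(diphenyl)silyl]oxy}-1-hydroxyethyl]-6-methyl-1,2-dioxan-3-yl}propanoic acid, via aldehyde 26 (not isolated)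
Conditions: O3, CH2Cl2, −78 °C; Me2S; then NaClO2, NaH2PO4, 2-methylbut-2-ene, t-BuOH/H2O, 0 °C to rt
Reagents that add atoms: ozone, [O-][O+]=O; sodium chlorite, [Na+].[O-]Cl=O
Why: Ozonolysis of the vinyl group and Pinnick oxidation of the crude aldehyde run under neutral to weakly acidic conditions, which should neither epimerise the α-stereocentre nor open the β-peroxy carbonyl compound.

Step 20
Reactants: 27 (2S)-2-{(3R,6R)-6-[(1S)-2-{[tert-butyl(diphenyl)silyl]oxy}-1-hydroxyethyl]-6-methyl-1,2-dioxan-3-yl}propanoic acid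
Product: 28 methyl (2S)-2-{(3R,6R)-6-[(1S)-2-{[tert-butyl(diphenyl)silyl]oxy}-1-hydroxyethyl]-6-methyl-1,2-dioxan-3-yl}propanoate
Conditions: Me3SiCHN2, toluene/MeOH, 0 °C
Reagents that add atoms: trimethylsilyldiazomethane, C[Si](C)(C)C=[N+]=[N-]
Why: Esterification with diazomethane generated in the flask is base-free and should leave the peroxide and the α-stereocentre intact.

Step 21
Reactants: 28 methyl (2S)-2-{(3R,6R)-6-[(1S)-2-{[tert-butyl(diphenyl)silyl]oxy}-1-hydroxyethyl]-6-methyl-1,2-dioxan-3-yl}propanoate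
Product: 29 methyl (2S)-2-{(3R,6R)-6-[(1S)-1,2-dihydroxyethyl]-6-methyl-1,2-dioxan-3-yl}propanoate
Conditions: HF·pyridine, THF/pyridine, 0 °C to rt
Reagents that add atoms: none
Why: Fluoride-mediated cleavage of the silyl ether under non-basic conditions should free the 1,2-diol.

Step 22
Reactants: 29 methyl (2S)-2-{(3R,6R)-6-[(1S)-1,2-dihydroxyethyl]-6-methyl-1,2-dioxan-3-yl}propanoate
Product: 30 methyl (2S)-2-[(3R,6R)-6-formyl-6-methyl-1,2-dioxan-3-yl]propanoate
Conditions: NaIO4, THF/pH 7 buffer, 0 °C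
Reagents that add atoms: none
Why: Periodate glycol cleavage should give the aldehyde on C6, which cannot enolise because C6 carries no hydrogen.

**Union and end game**

Step 23
Reactants: 17 [(2Z)-2-(5,5-dimethyl-3,4,5,6,7,8-hexahydronaphthalen-2(1H)-ylidene)ethyl]triphenylphosphonium bromide; 30 methyl (2S)-2-[(3R,6R)-6-formyl-6-methyl-1,2-dioxan-3-yl]propanoate
Product: 32 methyl (2S)-2-{(3R,6R)-6-[(3Z)-3-(5,5-dimethyl-3,4,5,6,7,8-hexahydronaphthalen-2(1H)-ylidene)prop-1-en-1-yl]-6-methyl-1,2-dioxan-3-yl}propanoate (either geometry at C1'=C2'), via ylide 31 (not isolated)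
Conditions: NaN(SiMe3)2 (1.0 equiv), THF, −78 °C; then 30, −78 to 0 °C
Reagents that add atoms: none
Why: Wittig reaction of the allylic ylide at its α-carbon with the aldehyde should keep the Z geometry of the existing trisubstituted alkene, as in Wittig reactions of neryl and geranyl phosphonium salts, and the geometry of the new disubstituted alkene does not matter.

Step 24
Reactants: 32 methyl (2S)-2-{(3R,6R)-6-[(3Z)-3-(5,5-dimethyl-3,4,5,6,7,8-hexahydronaphthalen-2(1H)-ylidene)prop-1-en-1-yl]-6-methyl-1,2-dioxan-3-yl}propanoate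
Product: 33 methyl (2S)-2-{(3R,6S)-6-[(3Z)-3-(5,5-dimethyl-3,4,5,6,7,8-hexahydronaphthalen-2(1H)-ylidene)propyl]-6-methyl-1,2-dioxan-3-yl}propanoate
Conditions: KO2CN=NCO2K, AcOH, CH2Cl2/MeOH, 0 °C to rt, added in portions
Reagents that add atoms: none
Why: Diimide reduction transfers hydrogen fastest to the least substituted alkene, so the disubstituted C1'=C2' bond should be saturated while the trisubstituted and tetrasubstituted alkenes and the O–O bond stay untouched.

Step 25
Reactants: 33 methyl (2S)-2-{(3R,6S)-6-[(3Z)-3-(5,5-dimethyl-3,4,5,6,7,8-hexahydronaphthalen-2(1H)-ylidene)propyl]-6-methyl-1,2-dioxan-3-yl}propanoate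
Product: 34 (2S)-2-{(3R,6S)-6-[(3Z)-3-(5,5-dimethyl-3,4,5,6,7,8-hexahydronaphthalen-2(1H)-ylidene)propyl]-6-methyl-1,2-dioxan-3-yl}propanoic acid
Conditions: LiOH, THF/H2O, 0 °C to rt; then 1 M HCl to pH 3
Reagents that add atoms: lithium hydroxide, [Li+].[OH-]
Why: Saponification of the methyl ester should be faster than enolisation of the β-peroxy ester, so the three stereocentres and the peroxide are kept.

**Compound list**
1 | resorcinol | Oc1cccc(O)c1 | starting material
2 | tert-butanol | CC(C)(C)O | starting material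
3 | 4-tert-butylbenzene-1,3-diol | CC(C)(C)c1ccc(O)cc1O | intermediate
4 | 2-tert-butyl-5-methoxyphenol | COc1ccc(C(C)(C)C)c(O)c1 | intermediate
5 | 2-tert-butyl-5-methoxyphenyl trifluoromethanesulfonate | COc1ccc(C(C)(C)C)c(OS(=O)(=O)C(F)(F)F)c1 | intermediate
6 | bis(trimethylsilyl)acetylene | C[Si](C)(C)C#C[Si](C)(C)C | starting material
7 | (6-methoxy-1,1-dimethyl-1,2-dihydronaphthalene-3,4-diyl)bis(trimethylsilane) | COc1ccc2c(c1)C([Si](C)(C)C)=C([Si](C)(C)C)CC2(C)C | intermediate
8 | 6-methoxy-1,1-dimethyl-1,2-dihydronaphthalene | COc1ccc2c(c1)C=CCC2(C)C | intermediate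
9 | 6-methoxy-1,1-dimethyl-1,2,3,4-tetrahydronaphthalene | COc1ccc2c(c1)CCCC2(C)C | intermediate
10 | 6-methoxy-1,1-dimethyl-1,2,3,4,5,8-hexahydronaphthalene | COC1=CCC2=C(C1)CCCC2(C)C | intermediate
11 | 5,5-dimethyl-3,4,5,6,7,8-hexahydronaphthalen-2(1H)-one | O=C1CCC2=C(C1)CCCC2(C)C | intermediate
12 | 5,5-dimethyl-3,4,5,6,7,8-hexahydronaphthalen-2-yl trifluoromethanesulfonate | O=S(=O)(OC1=CC2=C(CC1)C(C)(C)CCC2)C(F)(F)F | intermediate
13 | 6-ethenyl-1,1-dimethyl-1,2,3,4,7,8-hexahydronaphthalene | C=CC1=CC2=C(CC1)C(C)(C)CCC2 | intermediate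
14 | 2-[(2Z)-2-(5,5-dimethyl-3,4,5,6,7,8-hexahydronaphthalen-2(1H)-ylidene)ethyl]-4,4,5,5-tetramethyl-1,3,2-dioxaborolane | CC1(C)OB(C/C=C2/CCC3=C(CCCC3(C)C)C2)OC1(C)C | intermediate
15 | (2Z)-2-(5,5-dimethyl-3,4,5,6,7,8-hexahydronaphthalen-2(1H)-ylidene)ethan-1-ol | OC/C=C1/CCC2=C(CCCC2(C)C)C1 | intermediate
16 | (2Z)-2-(2-bromoethylidene)-5,5-dimethyl-1,2,3,4,5,6,7,8-octahydronaphthalene | BrC/C=C1/CCC2=C(CCCC2(C)C)C1 | intermediate
17 | [(2Z)-2-(5,5-dimethyl-3,4,5,6,7,8-hexahydronaphthalen-2(1H)-ylidene)ethyl]triphenylphosphonium bromide | [Br-].c1ccc(cc1)[P+](C/C=C2/CCC3=C(CCCC3(C)C)C2)(c1ccccc1)c1ccccc1 | intermediate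
18 | geraniol, (2E)-3,7-dimethylocta-2,6-dien-1-ol | CC(C)=CCC/C(C)=C/CO | starting material
19 | [(2S,3S)-3-methyl-3-(4-methylpent-3-en-1-yl)oxiran-2-yl]methanol | CC(C)=CCC[C@@]1(C)[C@H](CO)O1 | intermediate
20 | tert-butyl{[(2S,3S)-3-methyl-3-(4-methylpent-3-en-1-yl)oxiran-2-yl]methoxy}diphenylsilane | CC(C)=CCC[C@@]1(C)[C@H](CO[Si](c2ccccc2)(c2ccccc2)C(C)(C)C)O1 | intermediate
21 | 3-[(2S,3S)-3-({[tert-butyl(diphenyl)silyl]oxy}methyl)-2-methyloxiran-2-yl]propanal | O=CCC[C@@]1(C)[C@H](CO[Si](c2ccccc2)(c2ccccc2)C(C)(C)C)O1 | intermediate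
22 | (3R,4S)-6-[(2S,3S)-3-({[tert-butyl(diphenyl)silyl]oxy}methyl)-2-methyloxiran-2-yl]-3-methylhex-1-en-4-ol | C[C@H](C=C)[C@@H](O)CC[C@@]1(C)[C@H](CO[Si](c2ccccc2)(c2ccccc2)C(C)(C)C)O1 | intermediate
23 | (3R,4S)-6-[(2S,3S)-3-({[tert-butyl(diphenyl)silyl]oxy}methyl)-2-methyloxiran-2-yl]-3-methylhex-1-en-4-yl methanesulfonate | C[C@H](C=C)[C@@H](OS(C)(=O)=O)CC[C@@]1(C)[C@H](CO[Si](c2ccccc2)(c2ccccc2)C(C)(C)C)O1 | intermediate
24 | (3R,4S,7R,8S)-9-{[tert-butyl(diphenyl)silyl]oxy}-7-hydroperoxy-8-hydroxy-3,7-dimethylnon-1-en-4-yl methanesulfonate | C[C@H](C=C)[C@@H](OS(C)(=O)=O)CC[C@](C)([C@@H](O)CO[Si](c1ccccc1)(c1ccccc1)C(C)(C)C)OO | intermediate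
25 | (1S)-1-{(3R,6R)-6-[(2R)-but-3-en-2-yl]-3-methyl-1,2-dioxan-3-yl}-2-{[tert-butyl(diphenyl)silyl]oxy}ethan-1-ol | C[C@H](C=C)[C@H]1CC[C@](C)([C@@H](O)CO[Si](c2ccccc2)(c2ccccc2)C(C)(C)C)OO1 | intermediate
26 | (2S)-2-{(3R,6R)-6-[(1S)-2-{[tert-butyl(diphenyl)silyl]oxy}-1-hydroxyethyl]-6-methyl-1,2-dioxan-3-yl}propanal | C[C@H](C=O)[C@H]1CC[C@](C)([C@@H](O)CO[Si](c2ccccc2)(c2ccccc2)C(C)(C)C)OO1 | intermediate
27 | (2S)-2-{(3R,6R)-6-[(1S)-2-{[tert-butyl(diphenyl)silyl]oxy}-1-hydroxyethyl]-6-methyl-1,2-dioxan-3-yl}propanoic acid | C[C@H](C(=O)O)[C@H]1CC[C@](C)([C@@H](O)CO[Si](c2ccccc2)(c2ccccc2)C(C)(C)C)OO1 | intermediate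
28 | methyl (2S)-2-{(3R,6R)-6-[(1S)-2-{[tert-butyl(diphenyl)silyl]oxy}-1-hydroxyethyl]-6-methyl-1,2-dioxan-3-yl}propanoate | C[C@H](C(=O)OC)[C@H]1CC[C@](C)([C@@H](O)CO[Si](c2ccccc2)(c2ccccc2)C(C)(C)C)OO1 | intermediate
29 | methyl (2S)-2-{(3R,6R)-6-[(1S)-1,2-dihydroxyethyl]-6-methyl-1,2-dioxan-3-yl}propanoate | C[C@H](C(=O)OC)[C@H]1CC[C@](C)([C@@H](O)CO)OO1 | intermediate
30 | methyl (2S)-2-[(3R,6R)-6-formyl-6-methyl-1,2-dioxan-3-yl]propanoate | C[C@H](C(=O)OC)[C@H]1CC[C@](C)(C=O)OO1 | intermediate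
31 | [(2Z)-2-(5,5-dimethyl-3,4,5,6,7,8-hexahydronaphthalen-2(1H)-ylidene)ethylidene]triphenylphosphorane | C(/C=C1/CCC2=C(CCCC2(C)C)C1)=P(c1ccccc1)(c1ccccc1)c1ccccc1 | intermediate
32 | methyl (2S)-2-{(3R,6R)-6-[(3Z)-3-(5,5-dimethyl-3,4,5,6,7,8-hexahydronaphthalen-2(1H)-ylidene)prop-1-en-1-yl]-6-methyl-1,2-dioxan-3-yl}propanoate | C[C@H](C(=O)OC)[C@H]1CC[C@](C)(C=C/C=C2/CCC3=C(CCCC3(C)C)C2)OO1 | intermediate
33 | methyl (2S)-2-{(3R,6S)-6-[(3Z)-3-(5,5-dimethyl-3,4,5,6,7,8-hexahydronaphthalen-2(1H)-ylidene)propyl]-6-methyl-1,2-dioxan-3-yl}propanoate | C[C@H](C(=O)OC)[C@H]1CC[C@](C)(CC/C=C2/CCC3=C(CCCC3(C)C)C2)OO1 | intermediate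
34 | (2S)-2-{(3R,6S)-6-[(3Z)-3-(5,5-dimethyl-3,4,5,6,7,8-hexahydronaphthalen-2(1H)-ylidene)propyl]-6-methyl-1,2-dioxan-3-yl}propanoic acid | C[C@H](C(=O)O)[C@H]1CC[C@](C)(CC/C=C2/CCC3=C(CCCC3(C)C)C2)OO1 | target

**Totals**
Total step count: 25.
Longest linear sequence: 14 steps (steps 1–11 then 23–25; the dioxane branch, steps 12–22 then 23–25, is equally long).

**Three steps most likely to fail**

Step 4. Insertion of the hindered bis-silyl alkyne into the palladacycle may be too slow, so that reductive elimination to the four-membered ring or protodepalladation takes over. The fallback sets out from compound 1, returns at compound 9 (which enters step 6 directly), and closes ring A by Friedel–Crafts cyclialkylation instead. Mono-O-methylation of 1 (MeI, K2CO3) should give 3-methoxyphenol F1, and triflation (Tf2O, pyridine) 3-methoxyphenyl trifluoromethanesulfonate F2. A Heck reaction with 2-methylbut-3-en-2-ol (Pd(OAc)2, P(o-tol)3, Et3N) should give (3E)-4-(3-methoxyphenyl)-2-methylbut-3-en-2-ol F3, and hydrogenation (H2, Pd/C) 4-(3-methoxyphenyl)-2-methylbutan-2-ol F4. Polyphosphoric acid should then cyclise the tertiary cation para to the methoxy group to give 9.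

Step 9. Nickel hydride addition may occur across the wrong diene unit of the triene, or the Z selectivity may be eroded. The fallback sets out from compound 13, returns at compound 15, and uses the π-allylpalladium 1,4-hydrosilylation of 1,3-dienes followed by a Tamao–Fleming oxidation. HSiCl3 with PdCl2(PhCN)2/PPh3 should give trichloro[(2Z)-2-(5,5-dimethyl-3,4,5,6,7,8-hexahydronaphthalen-2(1H)-ylidene)ethyl]silane F5. Ethanolysis (EtOH, Et3N) should give triethoxy[(2Z)-2-(5,5-dimethyl-3,4,5,6,7,8-hexahydronaphthalen-2(1H)-ylidene)ethyl]silane F6, and oxidation (H2O2, KF, KHCO3) should give 15 with retention.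

Step 18. Base-induced elimination of the β-branched secondary mesylate, or fragmentation of the β-hydroxy hydroperoxide, may compete with ring closure. The fallback sets out from compound 21, returns at compound 28, and closes the ring by conjugate addition instead. A Wittig reaction of 21 with methyl 2-(triphenylphosphoranylidene)propanoate should give methyl (2E)-5-[(2S,3S)-3-({[tert-butyl(diphenyl)silyl]oxy}methyl)-2-methyloxiran-2-yl]-2-methylpent-2-enoate F7. Perhydrolysis as in step 17 should give methyl (2E,6R,7S)-8-{[tert-butyl(diphenyl)silyl]oxy}-6-hydroperoxy-7-hydroxy-2,6-dimethyloct-2-enoate F8. Intramolecular oxa-Michael addition of the hydroperoxide (Et2NH, CF3CH2OH) should then give the dioxane ester, from which 28 would have to be separated from its diastereomers at C3 and C2; this route gives up stereocontrol at those two centres.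

Further compounds
F1 | step 4 | 3-methoxyphenol | COc1cccc(O)c1
F2 | step 4 | 3-methoxyphenyl trifluoromethanesulfonate | COc1cccc(OS(=O)(=O)C(F)(F)F)c1
F3 | step 4 | (3E)-4-(3-methoxyphenyl)-2-methylbut-3-en-2-ol | COc1cccc(/C=C/C(C)(C)O)c1
F4 | step 4 | 4-(3-methoxyphenyl)-2-methylbutan-2-ol | COc1cccc(CCC(C)(C)O)c1
F5 | step 9 | trichloro[(2Z)-2-(5,5-dimethyl-3,4,5,6,7,8-hexahydronaphthalen-2(1H)-ylidene)ethyl]silane | Cl[Si](Cl)(Cl)C/C=C1/CCC2=C(CCCC2(C)C)C1
F6 | step 9 | triethoxy[(2Z)-2-(5,5-dimethyl-3,4,5,6,7,8-hexahydronaphthalen-2(1H)-ylidene)ethyl]silane | CCO[Si](OCC)(OCC)C/C=C1/CCC2=C(CCCC2(C)C)C1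
F7 | step 18 | methyl (2E)-5-[(2S,3S)-3-({[tert-butyl(diphenyl)silyl]oxy}methyl)-2-methyloxiran-2-yl]-2-methylpent-2-enoate | COC(=O)/C(C)=C/CC[C@@]1(C)[C@H](CO[Si](c2ccccc2)(c2ccccc2)C(C)(C)C)O1
F8 | step 18 | methyl (2E,6R,7S)-8-{[tert-butyl(diphenyl)silyl]oxy}-6-hydroperoxy-7-hydroxy-2,6-dimethyloct-2-enoate | COC(=O)/C(C)=C/CC[C@](C)([C@@H](O)CO[Si](c1ccccc1)(c1ccccc1)C(C)(C)C)OO
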